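**Plan**

1. Retrosynthesis: the three aryl silyl ethers come off last. Before that, ring B (the 2,3-dihydrobenzofuran) is cut at two neighbouring bonds at once, C5–CH2 (propane chain) and C4–CH2 (prenyl). This leads back to a 4,5-aryne of the dihydrobenzofuran, the 3-arylpropyl Grignard reagent of ring A, and prenyl bromide.
2. Enabling feature: C4 and C5 are vicinal ring carbons, and C4 sits next to the ring-fusion carbon C3a. The fused five-membered ring distorts and shields the aryne, so the carbon nucleophile should enter at C5 and the aryl–magnesium bond left at C4 takes the prenyl group. The 4-iodo-5-bromo aryne precursor follows from two innate substitutions, para to the free 7-OH and then para to O1.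
3. Forward, ring B half: o-eugenol → 3-prenylcatechol bis-silyl ether → Shi epoxidation → fluoride-triggered 5-exo closure of the dihydrofuran ring → iodination, silylation, bromination.
4. Forward, ring A half: umbelliferone → dihydrocoumarin (the lactone masks the 2-OH and holds the three-carbon chain) → O-prenylation → LiAlH4 → silylation → aromatic Claisen rearrangement (1,1-dimethylallyl group) → primary bromide. The chain is then joined to ring B and the silyl groups are removed.
5. Stereochemistry: the only stereocentre, C2 (R), comes from the reagent-controlled Shi epoxidation ((S)-epoxide from the L-fructose-derived ketone) and inversion at that carbon in the 5-exo epoxide opening. No later step touches it.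

Key step: step 16

Remark: o-eugenol, umbelliferone and the L-fructose-derived enantiomer of the Shi ketone are assumed to be purchasable; TBS = tert-butyldimethylsilyl.

**Route**

Step 1
Reactants: 1 o-eugenol (2-allyl-6-methoxyphenol)
Product: 2 3-allylbenzene-1,2-diol
Conditions: BBr3, CH2Cl2, −78 → 0 °C; then H2O
Reagents that add atoms: none
Why: Lewis-acid O-demethylation of the aryl methyl ether (bromide attacks the methyl group of the boron-bound ether) should free the catechol at low temperature without touching the allyl group.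

Step 2
Reactants: 2 3-allylbenzene-1,2-diol
Product: 3 3-allyl-1,2-bis(tert-butyldimethylsilyloxy)benzene
Conditions: TBSCl, imidazole, DMF, rt
Reagents that add atoms: tert-butyldimethylsilyl chloride, CC(C)(C)[Si](C)(C)Cl
Why: Silyl ether formation protects both phenols through the metathesis and the basic epoxidation and lets fluoride release the nucleophile later.

Step 3
Reactants: 3 3-allyl-1,2-bis(tert-butyldimethylsilyloxy)benzene
Product: 4 1,2-bis(tert-butyldimethylsilyloxy)-3-(3-methylbut-2-en-1-yl)benzene
Conditions: 2-methyl-2-butene (excess), second-generation Grubbs catalyst (3 mol%), CH2Cl2, 40 °C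
Reagents that add atoms: 2-methyl-2-butene, CC=C(C)C
Why: Olefin cross-metathesis of the terminal allyl arene with 2-methyl-2-butene should exchange the =CH2 terminus for an isopropylidene group and give the prenyl arene with loss of propene.

Step 4
Reactants: 4 1,2-bis(tert-butyldimethylsilyloxy)-3-(3-methylbut-2-en-1-yl)benzene
Product: 5 (S)-3-[2,3-bis(tert-butyldimethylsilyloxy)benzyl]-2,2-dimethyloxirane
Conditions: L-fructose-derived Shi ketone (30 mol%), Oxone (2KHSO5·KHSO4·K2SO4), K2CO3, Bu4NHSO4, MeCN–CH2(OMe)2–aq. Na2B4O7 buffer, 0 °C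
Reagents that add atoms: potassium peroxymonosulfate (KHSO5 of Oxone), [K+].[O-]S(=O)(=O)OO
Why: Shi asymmetric epoxidation, in which the chiral dioxirane made from the ketone transfers oxygen to one face of the trisubstituted alkene through a spiro transition state; the L-fructose-derived ketone should give the (S)-epoxide, the mirror image of the (R) series obtained with the D-fructose-derived ketone.

Step 5
Reactants: 5 (S)-3-[2,3-bis(tert-butyldimethylsilyloxy)benzyl]-2,2-dimethyloxirane
Product: 7 (R)-2-(2-hydroxypropan-2-yl)-2,3-dihydrobenzofuran-7-ol, via epoxy catechol phenoxide 6 (not isolated)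
Conditions: TBAF, THF, 0 °C → rt; then H2O
Reagents that add atoms: none
Why: Fluoride desilylation frees the phenoxide next to the side chain, which opens the epoxide at its secondary carbon in a 5-exo-tet SN2 closure with inversion, so the (S)-epoxide should become the (R)-configured C2 of the dihydrobenzofuran.

Step 6
Reactants: 7 (R)-2-(2-hydroxypropan-2-yl)-2,3-dihydrobenzofuran-7-ol
Product: 8 (R)-2-(2-hydroxypropan-2-yl)-4-iodo-2,3-dihydrobenzofuran-7-ol
Conditions: NIS, TsOH·H2O (10 mol%), MeCN, 0 °C
Reagents that add atoms: N-iodosuccinimide, O=C1CCC(=O)N1I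
Why: Electrophilic aromatic iodination of a 2-alkoxyphenol should go para to the free hydroxyl (C4), the strongest director, as it does with guaiacol-type phenols.

Step 7
Reactants: 8 (R)-2-(2-hydroxypropan-2-yl)-4-iodo-2,3-dihydrobenzofuran-7-ol
Product: 9 (R)-2-[7-(tert-butyldimethylsilyloxy)-4-iodo-2,3-dihydrobenzofuran-2-yl]propan-2-ol
Conditions: TBSCl, imidazole, DMF, rt
Reagents that add atoms: tert-butyldimethylsilyl chloride, CC(C)(C)[Si](C)(C)Cl
Why: Chemoselective silylation of the phenol (the tertiary alcohol is too hindered for TBSCl/imidazole) protects O7 for the organomagnesium chemistry and leaves the ring oxygen O1 as the strongest director for the next substitution.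

Step 8
Reactants: 9 (R)-2-[7-(tert-butyldimethylsilyloxy)-4-iodo-2,3-dihydrobenzofuran-2-yl]propan-2-ol
Product: 10 (R)-2-[5-bromo-7-(tert-butyldimethylsilyloxy)-4-iodo-2,3-dihydrobenzofuran-2-yl]propan-2-ol
Conditions: NBS, MeCN, 0 °C → rt, dark
Reagents that add atoms: N-bromosuccinimide, O=C1CCC(=O)N1Br
Why: Electrophilic aromatic bromination should go para to the ring oxygen O1 (C5), because C4 is occupied, O1 is held in conjugation by the five-membered ring, and C6 is flanked by the bulky silyl ether, which donates less than an alkyl ether.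

Step 9
Reactants: 11 umbelliferone (7-hydroxycoumarin)
Product: 12 7-hydroxychroman-2-one
Conditions: H2 (3 atm), 10% Pd/C, AcOH, rt
Reagents that add atoms: none
Why: Catalytic hydrogenation of the conjugated C3–C4 double bond of the coumarin should give the dihydrocoumarin, whose lactone masks the future ring A 2-hydroxyl and carries the three-carbon chain.

Step 10
Reactants: 12 7-hydroxychroman-2-one
Product: 13 7-(3-methylbut-2-en-1-yloxy)chroman-2-one
Conditions: prenyl bromide, K2CO3, acetone, 50 °C
Reagents that add atoms: prenyl bromide (1-bromo-3-methylbut-2-ene), CC(C)=CCBr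
Why: Williamson O-alkylation of the only free phenol gives the aryl prenyl ether, and because the lactone keeps the other ring A oxygen masked no regiochemical question arises.

Step 11
Reactants: 13 7-(3-methylbut-2-en-1-yloxy)chroman-2-one
Product: 14 2-(3-hydroxypropyl)-5-(3-methylbut-2-en-1-yloxy)phenol
Conditions: LiAlH4, THF, 0 °C → rt; aqueous work-up
Reagents that add atoms: none
Why: Hydride reduction of the aryl ester (lactone) opens the ring to the phenol and the primary alcohol without touching the prenyl ether.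

Step 12
Reactants: 14 2-(3-hydroxypropyl)-5-(3-methylbut-2-en-1-yloxy)phenol
Product: 15 tert-butyl{3-[2-(tert-butyldimethylsilyloxy)-4-(3-methylbut-2-en-1-yloxy)phenyl]propoxy}dimethylsilane
Conditions: TBSCl (2.4 equiv), imidazole, DMF, rt
Reagents that add atoms: tert-butyldimethylsilyl chloride, CC(C)(C)[Si](C)(C)Cl
Why: Silylation of the phenol and the primary alcohol protects both for the thermal rearrangement and places a bulky group next to the crowded ortho position of the prenyl ether.

Step 13
Reactants: 15 tert-butyl{3-[2-(tert-butyldimethylsilyloxy)-4-(3-methylbut-2-en-1-yloxy)phenyl]propoxy}dimethylsilane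
Product: 17 5-(tert-butyldimethylsilyloxy)-4-[3-(tert-butyldimethylsilyloxy)propyl]-2-(2-methylbut-3-en-2-yl)phenol, via ortho-dienone 16 (not isolated)
Conditions: PhNEt2, 170 °C, sealed tube, Ar
Reagents that add atoms: none
Why: Aromatic Claisen rearrangement ([3,3]-sigmatropic shift with allylic inversion, then tautomerization of the dienone) turns the O-prenyl ether into the C-bound 1,1-dimethylallyl group; of the two ortho positions the one between the two oxygens is crowded by the silyl ether, so migration should go to C5, as in related 2-alkoxy-4-prenyloxyarenes.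

Step 14
Reactants: 17 5-(tert-butyldimethylsilyloxy)-4-[3-(tert-butyldimethylsilyloxy)propyl]-2-(2-methylbut-3-en-2-yl)phenol
Product: 18 1,5-bis(tert-butyldimethylsilyloxy)-2-[3-(tert-butyldimethylsilyloxy)propyl]-4-(2-methylbut-3-en-2-yl)benzene
Conditions: TBSOTf, 2,6-lutidine, CH2Cl2, 0 °C
Reagents that add atoms: tert-butyldimethylsilyl triflate, CC(C)(C)[Si](C)(C)OS(=O)(=O)C(F)(F)F
Why: Silylation of the hindered phenol with the more reactive silyl triflate and a non-nucleophilic base completes the protection of ring A.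

Step 15
Reactants: 18 1,5-bis(tert-butyldimethylsilyloxy)-2-[3-(tert-butyldimethylsilyloxy)propyl]-4-(2-methylbut-3-en-2-yl)benzene
Product: 19 1-(3-bromopropyl)-2,4-bis(tert-butyldimethylsilyloxy)-5-(2-methylbut-3-en-2-yl)benzene
Conditions: Ph3PBr2, CH2Cl2, 0 °C → rt
Reagents that add atoms: triphenylphosphine dibromide, BrP(Br)(c1ccccc1)(c1ccccc1)c1ccccc1
Why: Triphenylphosphine dibromide converts primary alkyl silyl ethers directly into bromides (oxyphosphonium formation and SN2 displacement by bromide) while aryl silyl ethers stay intact, and no free bromine is present that could add to the vinyl group.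

Step 16
Reactants: 10 (R)-2-[5-bromo-7-(tert-butyldimethylsilyloxy)-4-iodo-2,3-dihydrobenzofuran-2-yl]propan-2-ol and 19 1-(3-bromopropyl)-2,4-bis(tert-butyldimethylsilyloxy)-5-(2-methylbut-3-en-2-yl)benzene
Product: 24 (R)-2-{5-[3-(2,4-bis(tert-butyldimethylsilyloxy)-5-(2-methylbut-3-en-2-yl)phenyl)propyl]-7-(tert-butyldimethylsilyloxy)-4-(3-methylbut-2-en-1-yl)-2,3-dihydrobenzofuran-2-yl}propan-2-ol, via alkylmagnesium bromide 20 (not isolated), via arylmagnesium chloride 21 (not isolated), via 4,5-aryne 22 (not isolated), via C4-arylmagnesium bromide 23 (not isolated)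
Conditions: 19, Mg turnings, THF, rt (gives 20, 1.6 equiv); 10, i-PrMgCl·LiCl (2.05 equiv), THF, −40 °C; add 20, −40 → 45 °C; then CuBr·SMe2 (10 mol%), prenyl bromide (3 equiv), −20 °C → rt; aq. NH4Cl
Reagents that add atoms: prenyl bromide (1-bromo-3-methylbut-2-ene), CC(C)=CCBr
Why: After deprotonation of the tertiary alcohol, iodine–magnesium exchange at C4 gives arylmagnesium 21, which on warming loses MgBrCl to the 4,5-aryne 22; the primary alkylmagnesium bromide 20 adds across the strained triple bond (carbomagnesiation), forging the C5–CH2 bond and leaving an aryl–magnesium bond at C4 (23), which copper-catalysed SN2 allylation with prenyl bromide turns into the C4-prenyl group. The closest known reaction type is the three-component coupling of an aryne from an ortho-dihaloarene with an organomagnesium or organolithium nucleophile and an electrophile (aryne carbometalation with electrophilic trapping). No ring is closed and no stereocentre is formed; C2 is remote and not acidic, so its configuration should be kept. The step needs attack of the nucleophile at C5: the fused five-membered ring compresses the internal angle at C4 (next to ring-fusion carbon C3a) and opens it at C5, which makes C5 the more electrophilic terminus, the C3 methylene shields C4, and the inductive effects of O1 and O7 on the two possible aryl anions cancel. It also needs exchange at iodine before bromine (secured by the halogen reactivity order and the low temperature) and attack of the C4 aryl-metal at the primary carbon of prenyl bromide (secured by its two ortho substituents, which disfavour formation of a quaternary centre).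

Step 17
Reactants: 24 (R)-2-{5-[3-(2,4-bis(tert-butyldimethylsilyloxy)-5-(2-methylbut-3-en-2-yl)phenyl)propyl]-7-(tert-butyldimethylsilyloxy)-4-(3-methylbut-2-en-1-yl)-2,3-dihydrobenzofuran-2-yl}propan-2-ol
Product: 25 4-{3-[(2R)-7-hydroxy-2-(2-hydroxypropan-2-yl)-4-(3-methylbut-2-en-1-yl)-2,3-dihydro-1-benzofuran-5-yl]propyl}-6-(2-methylbut-3-en-2-yl)benzene-1,3-diol (CNP0189999.1)
Conditions: TBAF (3.5 equiv), THF, 0 °C, Ar; then H2O
Reagents that add atoms: none
Why: Fluoride cleavage of the three aryl silyl ethers (desilylation) releases the three phenols under non-acidic conditions, which the prenyl group, the 1,1-dimethylallyl group and the tertiary alcohol should survive.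

**Compound list**

1 | o-eugenol (2-allyl-6-methoxyphenol) | C=CCc1cccc(OC)c1O | starting material
2 | 3-allylbenzene-1,2-diol | C=CCc1cccc(O)c1O | intermediate
3 | 3-allyl-1,2-bis(tert-butyldimethylsilyloxy)benzene | C=CCc1cccc(O[Si](C)(C)C(C)(C)C)c1O[Si](C)(C)C(C)(C)C | intermediate
4 | 1,2-bis(tert-butyldimethylsilyloxy)-3-(3-methylbut-2-en-1-yl)benzene | CC(C)=CCc1cccc(O[Si](C)(C)C(C)(C)C)c1O[Si](C)(C)C(C)(C)C | intermediate
5 | (S)-3-[2,3-bis(tert-butyldimethylsilyloxy)benzyl]-2,2-dimethyloxirane | CC1(C)O[C@H]1Cc1cccc(O[Si](C)(C)C(C)(C)C)c1O[Si](C)(C)C(C)(C)C | intermediate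
6 | (S)-3-[(3,3-dimethyloxiran-2-yl)methyl]benzene-1,2-diol (formed as its phenoxide) | CC1(C)O[C@H]1Cc1cccc(O)c1O | intermediate
7 | (R)-2-(2-hydroxypropan-2-yl)-2,3-dihydrobenzofuran-7-ol | CC(C)(O)[C@H]1Cc2cccc(O)c2O1 | intermediate
8 | (R)-2-(2-hydroxypropan-2-yl)-4-iodo-2,3-dihydrobenzofuran-7-ol | CC(C)(O)[C@H]1Cc2c(I)ccc(O)c2O1 | intermediate
9 | (R)-2-[7-(tert-butyldimethylsilyloxy)-4-iodo-2,3-dihydrobenzofuran-2-yl]propan-2-ol | CC(C)(O)[C@H]1Cc2c(I)ccc(O[Si](C)(C)C(C)(C)C)c2O1 | intermediate
10 | (R)-2-[5-bromo-7-(tert-butyldimethylsilyloxy)-4-iodo-2,3-dihydrobenzofuran-2-yl]propan-2-ol | CC(C)(O)[C@H]1Cc2c(I)c(Br)cc(O[Si](C)(C)C(C)(C)C)c2O1 | intermediate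
11 | umbelliferone (7-hydroxycoumarin) | O=c1ccc2ccc(O)cc2o1 | starting material
12 | 7-hydroxychroman-2-one | O=C1CCc2ccc(O)cc2O1 | intermediate
13 | 7-(3-methylbut-2-en-1-yloxy)chroman-2-one | CC(C)=CCOc1ccc2CCC(=O)Oc2c1 | intermediate
14 | 2-(3-hydroxypropyl)-5-(3-methylbut-2-en-1-yloxy)phenol | CC(C)=CCOc1ccc(CCCO)c(O)c1 | intermediate
15 | tert-butyl{3-[2-(tert-butyldimethylsilyloxy)-4-(3-methylbut-2-en-1-yloxy)phenyl]propoxy}dimethylsilane | CC(C)=CCOc1ccc(CCCO[Si](C)(C)C(C)(C)C)c(O[Si](C)(C)C(C)(C)C)c1 | intermediate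
16 | 3-(tert-butyldimethylsilyloxy)-4-[3-(tert-butyldimethylsilyloxy)propyl]-6-(2-methylbut-3-en-2-yl)cyclohexa-2,4-dien-1-one (ortho-dienone) | C=CC(C)(C)C1C=C(CCCO[Si](C)(C)C(C)(C)C)C(O[Si](C)(C)C(C)(C)C)=CC1=O | intermediate
17 | 5-(tert-butyldimethylsilyloxy)-4-[3-(tert-butyldimethylsilyloxy)propyl]-2-(2-methylbut-3-en-2-yl)phenol | C=CC(C)(C)c1cc(CCCO[Si](C)(C)C(C)(C)C)c(O[Si](C)(C)C(C)(C)C)cc1O | intermediate
18 | 1,5-bis(tert-butyldimethylsilyloxy)-2-[3-(tert-butyldimethylsilyloxy)propyl]-4-(2-methylbut-3-en-2-yl)benzene | C=CC(C)(C)c1cc(CCCO[Si](C)(C)C(C)(C)C)c(O[Si](C)(C)C(C)(C)C)cc1O[Si](C)(C)C(C)(C)C | intermediate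
19 | 1-(3-bromopropyl)-2,4-bis(tert-butyldimethylsilyloxy)-5-(2-methylbut-3-en-2-yl)benzene | C=CC(C)(C)c1cc(CCCBr)c(O[Si](C)(C)C(C)(C)C)cc1O[Si](C)(C)C(C)(C)C | intermediate
20 | {3-[2,4-bis(tert-butyldimethylsilyloxy)-5-(2-methylbut-3-en-2-yl)phenyl]propyl}magnesium bromide | C=CC(C)(C)c1cc(CCC[Mg]Br)c(O[Si](C)(C)C(C)(C)C)cc1O[Si](C)(C)C(C)(C)C | intermediate
21 | C4-arylmagnesium chloride of 10 (5-bromo-4-chloromagnesio compound, as its chloromagnesium alkoxide) | CC(C)(O[Mg]Cl)[C@H]1Cc2c([Mg]Cl)c(Br)cc(O[Si](C)(C)C(C)(C)C)c2O1 | intermediate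
22 | (R)-7-(tert-butyldimethylsilyloxy)-4,5-didehydro-2,3-dihydrobenzofuran-2-yl aryne (chloromagnesium alkoxide of the 2-hydroxypropan-2-yl group) | CC(C)(O[Mg]Cl)[C@H]1CC2=C(O1)C(O[Si](C)(C)C(C)(C)C)=CC#C2 | intermediate
23 | C4-arylmagnesium bromide carrying the ring A propyl chain at C5 (chloromagnesium alkoxide) | CC(C)(O[Mg]Cl)[C@H]1Cc2c([Mg]Br)c(CCCc3cc(C(C)(C)C=C)c(O[Si](C)(C)C(C)(C)C)cc3O[Si](C)(C)C(C)(C)C)cc(O[Si](C)(C)C(C)(C)C)c2O1 | intermediate
24 | (R)-2-{5-[3-(2,4-bis(tert-butyldimethylsilyloxy)-5-(2-methylbut-3-en-2-yl)phenyl)propyl]-7-(tert-butyldimethylsilyloxy)-4-(3-methylbut-2-en-1-yl)-2,3-dihydrobenzofuran-2-yl}propan-2-ol | CC(C)(O)[C@H]1Cc2c(CC=C(C)C)c(CCCc3cc(C(C)(C)C=C)c(O[Si](C)(C)C(C)(C)C)cc3O[Si](C)(C)C(C)(C)C)cc(O[Si](C)(C)C(C)(C)C)c2O1 | intermediate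
25 | 4-{3-[(2R)-7-hydroxy-2-(2-hydroxypropan-2-yl)-4-(3-methylbut-2-en-1-yl)-2,3-dihydro-1-benzofuran-5-yl]propyl}-6-(2-methylbut-3-en-2-yl)benzene-1,3-diol (CNP0189999.1) | CC(C)(O)[C@H]1Cc2c(CC=C(C)C)c(CCCc3cc(C(C)(C)C=C)c(O)cc3O)cc(O)c2O1 | target

**Summary**

Total step count: 17. Longest linear sequence: 10 steps (steps 1–8, 16 and 17).

Steps most likely to fail:

1. Step 16. The alkylmagnesium reagent may add at C4 instead of C5, the aryne may be reduced by β-hydride transfer from the Grignard reagent, or it may be consumed by the aryl Grignard itself, so the three-component union may give a regioisomer mixture or little coupled product. The fallback sets out from 10 and 19 and returns at 24. Compound 10 is treated with i-PrMgCl·LiCl at −40 °C and, before any warming, with CuBr·SMe2 and prenyl bromide. This should give (R)-2-[5-bromo-7-(tert-butyldimethylsilyloxy)-4-(3-methylbut-2-en-1-yl)-2,3-dihydrobenzofuran-2-yl]propan-2-ol F1, because the ortho-bromo arylmagnesium is stable at that temperature. Bromide 19 is converted with zinc dust and LiCl in THF into {3-[2,4-bis(tert-butyldimethylsilyloxy)-5-(2-methylbut-3-en-2-yl)phenyl]propyl}zinc bromide F2. Negishi coupling of F1 with F2 (Pd(OAc)2, SPhos, THF, 50 °C) should then give 24 with the regiochemistry fixed by the position of the bromine.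

2. Step 13. The sigmatropic shift may go to the position between the two oxygens, or the ortho-(1,1-dimethylallyl)phenol may rearrange further on prolonged heating. The fallback sets out from 12 and returns at 18, and places the group by cross-coupling instead. Bromination of 12 with NBS ortho to the free hydroxyl should give 6-bromo-7-hydroxychroman-2-one F3. Reduction with LiAlH4 gives 4-bromo-6-(3-hydroxypropyl)benzene-1,3-diol F4, and silylation with TBSCl and imidazole gives 1-bromo-2,4-bis(tert-butyldimethylsilyloxy)-5-[3-(tert-butyldimethylsilyloxy)propyl]benzene F5. A γ-selective Suzuki–Miyaura coupling of F5 with prenylboronic acid pinacol ester (Pd(OAc)2, bulky dialkylbiarylphosphine, aq. K3PO4, THF, 40 °C) should deliver 18.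

3. Step 8. Bromination may take place ortho to the silyloxy group (C6) or displace the iodine, which would give the wrong dihalide pattern. The fallback sets out from 8 and returns at 10, and steers the substitution with an ester instead of the silyl ether. Acylation of 8 with pivaloyl chloride and Et3N gives (R)-2-(2-hydroxypropan-2-yl)-4-iodo-2,3-dihydrobenzofuran-7-yl pivalate F6, in which the acyloxy group no longer competes with O1. Bromination with NBS should then give (R)-5-bromo-2-(2-hydroxypropan-2-yl)-4-iodo-2,3-dihydrobenzofuran-7-yl pivalate F7. Methanolysis (K2CO3, MeOH) gives (R)-5-bromo-2-(2-hydroxypropan-2-yl)-4-iodo-2,3-dihydrobenzofuran-7-ol F8, and silylation with TBSCl and imidazole gives 10.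

Further compounds
F1 | step 16 | (R)-2-[5-bromo-7-(tert-butyldimethylsilyloxy)-4-(3-methylbut-2-en-1-yl)-2,3-dihydrobenzofuran-2-yl]propan-2-ol | CC(C)(O)[C@H]1Cc2c(CC=C(C)C)c(Br)cc(O[Si](C)(C)C(C)(C)C)c2O1
F2 | step 16 | {3-[2,4-bis(tert-butyldimethylsilyloxy)-5-(2-methylbut-3-en-2-yl)phenyl]propyl}zinc bromide | C=CC(C)(C)c1cc(CCC[Zn]Br)c(O[Si](C)(C)C(C)(C)C)cc1O[Si](C)(C)C(C)(C)C
F3 | step 13 | 6-bromo-7-hydroxychroman-2-one | O=C1CCc2cc(Br)c(O)cc2O1
F4 | step 13 | 4-bromo-6-(3-hydroxypropyl)benzene-1,3-diol | OCCCc1cc(Br)c(O)cc1O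
F5 | step 13 | 1-bromo-2,4-bis(tert-butyldimethylsilyloxy)-5-[3-(tert-butyldimethylsilyloxy)propyl]benzene | CC(C)(C)[Si](C)(C)OCCCc1cc(Br)c(O[Si](C)(C)C(C)(C)C)cc1O[Si](C)(C)C(C)(C)C
F6 | step 8 | (R)-2-(2-hydroxypropan-2-yl)-4-iodo-2,3-dihydrobenzofuran-7-yl pivalate | CC(C)(O)[C@H]1Cc2c(I)ccc(OC(=O)C(C)(C)C)c2O1
F7 | step 8 | (R)-5-bromo-2-(2-hydroxypropan-2-yl)-4-iodo-2,3-dihydrobenzofuran-7-yl pivalate | CC(C)(O)[C@H]1Cc2c(I)c(Br)cc(OC(=O)C(C)(C)C)c2O1
F8 | step 8 | (R)-5-bromo-2-(2-hydroxypropan-2-yl)-4-iodo-2,3-dihydrobenzofuran-7-ol | CC(C)(O)[C@H]1Cc2c(I)c(Br)cc(O)c2O1
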